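**Retrosynthetic overview** (prostaglandin numbering, listed from the first bond made to the last)
- No ring is formed: the cyclopentane is bought as 3-ethoxycyclopent-2-en-1-one 1.
- C9–O is made first, by enantioselective oxygenation of 1 to silyloxy enone 4; this single centre then controls C8 and C12.
- C7–C8 by allyl Grignard addition with carbonyl transposition (7); C8–H and C12–C13 in one pot by conjugate reduction and Michael addition to oct-1-en-3-one 8 (11).
- C5=C6 by Z-selective cross-metathesis with silyl hex-5-enoate 13 (14); both silyl groups leave together to give target 15.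

Assumption: the sense of induction of the (R,R)-manganese salen catalyst in step 1 is assigned by analogy with indene-type cyclic conjugated alkenes; if the measured configuration is opposite, the equally available (S,S)-catalyst is used with nothing else changed.

**Step 1**
Reactants: 1 3-ethoxycyclopent-2-en-1-one
Product: 4 (5S)-5-[(tert-butyldimethylsilyl)oxy]-3-ethoxycyclopent-2-en-1-one, via silyl dienol ether 2 (not isolated), via silyloxy epoxide 3 (not isolated)
Conditions: LiN(iPr)2, THF, −78 °C; TBSCl, DMPU, −78 to 0 °C; pentane, filter, concentrate cold; then (R,R)-Jacobsen catalyst C36H52ClMnN2O2 [(R,R)-N,N'-bis(3,5-di-tert-butylsalicylidene)cyclohexane-1,2-diamine manganese chloride] (5 mol %), PhIO (1.3 equiv), 4-phenylpyridine N-oxide (20 mol %), 4 Å MS, CH2Cl2, −30 °C to rt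
Reagents that add atoms: tert-butyldimethylsilyl chloride, CC(C)(C)[Si](C)(C)Cl; iodosylbenzene, O=Ic1ccccc1
Why: Proposed new method: the chiral oxo-manganese salen species should transfer oxygen to one enantiotopic face of the terminal silyl enol ether C=C of diene 2 (attack at the CH terminus gives the intermediate stabilised by both the silyloxy and the ethoxy group), and under anhydrous PhIO conditions the silyloxy epoxide 3 opens to an ethoxy-stabilised oxocarbenium ion whose TBS group shifts from oxygen to oxygen, so the C9–O bond and the (S) centre are set in the oxygen-transfer event and the product arrives already protected; the closest known reactions are the Jacobsen–Katsuki epoxidation of cyclic conjugated dienes and simple silyl enol ethers and the Rubottom oxidation, neither shown on a 1-alkoxy-3-silyloxycyclopentadiene with retention of the silyl group.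

**Step 2**
Reactants: 4 (5S)-5-[(tert-butyldimethylsilyl)oxy]-3-ethoxycyclopent-2-en-1-one; 5 allylmagnesium bromide
Product: 7 (4S)-4-[(tert-butyldimethylsilyl)oxy]-3-(prop-2-en-1-yl)cyclopent-2-en-1-one, via tertiary allylic alcohol 6 (not isolated)
Conditions: CH2=CHCH2MgBr (1.3 equiv), THF, −78 °C; then 1 M aq HCl, THF, 0 °C
Reagents that add atoms: water, O
Why: 1,2-addition of the allyl Grignard reagent to the vinylogous ester carbonyl outruns enolisation at −78 °C, and acid hydrolysis with loss of ethanol and water transposes the carbonyl (Stork–Danheiser sequence), so the oxygenated carbon becomes the γ-carbon of the new enone untouched while the carbinol centre of 6 is destroyed.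

**Step 3**
Reactants: 7 (4S)-4-[(tert-butyldimethylsilyl)oxy]-3-(prop-2-en-1-yl)cyclopent-2-en-1-one; 8 oct-1-en-3-one
Product: 11 (2R,3R,4S)-4-[(tert-butyldimethylsilyl)oxy]-2-(3-oxooctyl)-3-(prop-2-en-1-yl)cyclopentan-1-one, via ring enol silane 9 (not isolated), via side-chain enol silane 10 (not isolated)
Conditions: [(Ph3P)CuH]6 (5 mol % Cu), PhMe2SiH (1.3 equiv), toluene, 0 °C to rt; then CH2Cl2, 8 (1.5 equiv), Sc(OTf)3 (10 mol %), −78 °C; aq NaHCO3, then 0.5 M HCl/THF, 0 °C
Reagents that add atoms: none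
Why: copper hydride conjugate reduction delivers hydride to the β-carbon on the face anti to the adjacent OTBS group (allyl and OTBS become cis at C8/C9) and gives the enol silane 9 regiospecifically on the C12 side, away from the silyloxy carbon, which then undergoes a Lewis-acid Mukaiyama–Michael addition to 8 anti to the allyl group (C8/C12 trans, also the thermodynamic arrangement).

**Step 4**
Reactants: 12 hex-5-enoic acid
Product: 13 tri(propan-2-yl)silyl hex-5-enoate
Conditions: iPr3SiCl (1.05 equiv), Et3N, CH2Cl2, 0 °C to rt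
Reagents that add atoms: chlorotri(propan-2-yl)silane, CC(C)[Si](Cl)(C(C)C)C(C)C
Why: silyl esterification masks the acid, which the metathesis catalyst does not tolerate, as a group that the final fluoride step removes; no stereocentre is involved.

**Step 5**
Reactants: 11 (2R,3R,4S)-4-[(tert-butyldimethylsilyl)oxy]-2-(3-oxooctyl)-3-(prop-2-en-1-yl)cyclopentan-1-one; 13 tri(propan-2-yl)silyl hex-5-enoate
Product: 14 tri(propan-2-yl)silyl (5Z)-7-[(1R,2R,5S)-5-[(tert-butyldimethylsilyl)oxy]-3-oxo-2-(3-oxooctyl)cyclopentyl]hept-5-enoate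
Conditions: 13 (4 equiv), cyclometalated nitrato ruthenium catalyst C32H41N3O4Ru [Ru(NO3)(=CH-C6H4-2-OiPr)(N-mesityl-N'-adamantylimidazolidinylidene, metalated at adamantyl)] (5 mol %), THF, 35 °C, static vacuum
Reagents that add atoms: none
Why: Z-selective olefin cross-metathesis, in which the chelated carbene forces both metallacyclobutane substituents to the same side; ketones, silyl ether and silyl ester are tolerated and no stereocentre is touched.

**Step 6**
Reactants: 14 tri(propan-2-yl)silyl (5Z)-7-[(1R,2R,5S)-5-[(tert-butyldimethylsilyl)oxy]-3-oxo-2-(3-oxooctyl)cyclopentyl]hept-5-enoate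
Product: 15 (5Z)-7-[(1R,2R,5S)-5-hydroxy-3-oxo-2-(3-oxooctyl)cyclopentyl]hept-5-enoic acid (13,14-dihydro-15-keto-PGD2)
Conditions: 48 % aq HF, MeCN, 0 °C to rt
Reagents that add atoms: none
Why: fluoride-driven desilylation cleaves the silyl ester and the secondary silyl ether under mildly acidic, non-basic conditions, which avoids β-elimination of the β-hydroxy ketone and leaves all three stereocentres and the Z-alkene unchanged.

**Compound list**
1 | 3-ethoxycyclopent-2-en-1-one | CCOC1=CC(=O)CC1 | starting material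
2 | 1-ethoxy-3-[(tert-butyldimethylsilyl)oxy]cyclopenta-1,3-diene | CCOC1=CC(O[Si](C)(C)C(C)(C)C)=CC1 | intermediate
3 | (1S,5S)-1-[(tert-butyldimethylsilyl)oxy]-3-ethoxy-6-oxabicyclo[3.1.0]hex-2-ene | CCOC1=C[C@@]2(O[Si](C)(C)C(C)(C)C)O[C@H]2C1 | intermediate
4 | (5S)-5-[(tert-butyldimethylsilyl)oxy]-3-ethoxycyclopent-2-en-1-one | CCOC1=CC(=O)[C@@H](O[Si](C)(C)C(C)(C)C)C1 | intermediate
5 | allylmagnesium bromide | C=CC[Mg]Br | starting material
6 | (1R,5S)-5-[(tert-butyldimethylsilyl)oxy]-3-ethoxy-1-(prop-2-en-1-yl)cyclopent-2-en-1-ol (allyl trans to the silyloxy group, expected major epimer; either epimer gives 7) | C=CC[C@@]1(O)C=C(OCC)C[C@@H]1O[Si](C)(C)C(C)(C)C | intermediate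
7 | (4S)-4-[(tert-butyldimethylsilyl)oxy]-3-(prop-2-en-1-yl)cyclopent-2-en-1-one | C=CCC1=CC(=O)C[C@@H]1O[Si](C)(C)C(C)(C)C | intermediate
8 | oct-1-en-3-one | C=CC(=O)CCCCC | starting material
9 | tert-butyl{[(1S,2R)-4-{[dimethyl(phenyl)silyl]oxy}-2-(prop-2-en-1-yl)cyclopent-3-en-1-yl]oxy}dimethylsilane (allyl and OTBS cis) | C=CC[C@@H]1C=C(O[Si](C)(C)c2ccccc2)C[C@@H]1O[Si](C)(C)C(C)(C)C | intermediate
10 | (2R,3R,4S)-4-[(tert-butyldimethylsilyl)oxy]-2-[(2Z)-3-{[dimethyl(phenyl)silyl]oxy}oct-2-en-1-yl]-3-(prop-2-en-1-yl)cyclopentan-1-one | CCCCC/C(O[Si](C)(C)c1ccccc1)=C/C[C@H]1C(=O)C[C@H](O[Si](C)(C)C(C)(C)C)[C@@H]1CC=C | intermediate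
11 | (2R,3R,4S)-4-[(tert-butyldimethylsilyl)oxy]-2-(3-oxooctyl)-3-(prop-2-en-1-yl)cyclopentan-1-one | CCCCCC(=O)CC[C@H]1C(=O)C[C@H](O[Si](C)(C)C(C)(C)C)[C@@H]1CC=C | intermediate
12 | hex-5-enoic acid | C=CCCCC(=O)O | starting material
13 | tri(propan-2-yl)silyl hex-5-enoate | C=CCCCC(=O)O[Si](C(C)C)(C(C)C)C(C)C | intermediate
14 | tri(propan-2-yl)silyl (5Z)-7-[(1R,2R,5S)-5-[(tert-butyldimethylsilyl)oxy]-3-oxo-2-(3-oxooctyl)cyclopentyl]hept-5-enoate | CCCCCC(=O)CC[C@H]1C(=O)C[C@H](O[Si](C)(C)C(C)(C)C)[C@@H]1C/C=C\CCCC(=O)O[Si](C(C)C)(C(C)C)C(C)C | intermediate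
15 | (5Z)-7-[(1R,2R,5S)-5-hydroxy-3-oxo-2-(3-oxooctyl)cyclopentyl]hept-5-enoic acid (13,14-dihydro-15-keto-PGD2) | CCCCCC(=O)CC[C@H]1C(=O)C[C@H](O)[C@@H]1C/C=C\CCCC(=O)O | target

**Step count and risks**
Total steps: 6. Longest linear sequence: 5 (steps 1, 2, 3, 5, 6).

The three steps most likely to fail are steps 1, 3 and 5.

Step 1 is the proposed oxygenation; the risks are low enantioselectivity, attack at the other enol ether double bond, or loss of the silyl group. The fallback uses known chemistry, sets out from 1 and comes back at 4. α′-Acetoxylation of 1 with Mn(OAc)3·2H2O in refluxing benzene gives racemic 5-acetoxy-3-ethoxycyclopent-2-en-1-one F1. Lipase-catalysed enantioselective hydrolysis (Amano PS lipase, pH 7 phosphate buffer) removes the (R)-enantiomer as (5R)-3-ethoxy-5-hydroxycyclopent-2-en-1-one F2, which is discarded, and leaves (5S)-5-acetoxy-3-ethoxycyclopent-2-en-1-one F3. If the enzyme shows the opposite preference, the (S)-alcohol is collected directly. Pig liver esterase at pH 7 converts F3 into (5S)-3-ethoxy-5-hydroxycyclopent-2-en-1-one F4, and TBSCl with imidazole in DMF gives 4.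

Step 3 may fail through a sluggish or messy one-pot Michael addition, or through elimination of the silyloxy group if the enolate equilibrates. The fallback sets out from 7 and comes back at 11. Compound 7 is reduced as in step 3, but 9 is isolated by filtration through basic alumina and cleaved with MeLi (THF, −78 °C) to the regiodefined enolate lithium (3R,4S)-4-[(tert-butyldimethylsilyl)oxy]-3-(prop-2-en-1-yl)cyclopent-1-en-1-olate F5. At −78 °C this adds to the non-polymerising α-silyl enone 2-(trimethylsilyl)oct-1-en-3-one F6, prepared from hexanoyl chloride and 1-(trimethylsilyl)vinylmagnesium bromide with catalytic CuI (Stork–Ganem Michael addition). The adduct is (2R,3R,4S)-4-[(tert-butyldimethylsilyl)oxy]-2-[3-oxo-2-(trimethylsilyl)octyl]-3-(prop-2-en-1-yl)cyclopentan-1-one F7, a mixture at the silyl-bearing carbon. KF in MeOH at 0 °C removes the C-silyl group and delivers 11.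

Step 5 may give insufficient Z-selectivity or conversion with the β-branched allyl group. The fallback sets out from 11 and comes back at 15. Ozonolysis of the allyl group (O3, CH2Cl2, −78 °C; PPh3) gives 2-[(1R,2R,5S)-5-[(tert-butyldimethylsilyl)oxy]-3-oxo-2-(3-oxooctyl)cyclopentyl]acetaldehyde F8. An aldehyde-selective Wittig reaction with 1.1 equiv of the salt-free ylide from (4-carboxybutyl)triphenylphosphonium bromide and KN(SiMe3)2 (THF, −78 °C) gives (5Z)-7-[(1R,2R,5S)-5-[(tert-butyldimethylsilyl)oxy]-3-oxo-2-(3-oxooctyl)cyclopentyl]hept-5-enoic acid F9. Aqueous HF in MeCN, as in step 6, then gives 15.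

**Further compounds**
F1 | step 1 | racemic 5-acetoxy-3-ethoxycyclopent-2-en-1-one | CCOC1=CC(=O)C(OC(C)=O)C1
F2 | step 1 | (5R)-3-ethoxy-5-hydroxycyclopent-2-en-1-one | CCOC1=CC(=O)[C@H](O)C1
F3 | step 1 | (5S)-5-acetoxy-3-ethoxycyclopent-2-en-1-one | CCOC1=CC(=O)[C@@H](OC(C)=O)C1
F4 | step 1 | (5S)-3-ethoxy-5-hydroxycyclopent-2-en-1-one | CCOC1=CC(=O)[C@@H](O)C1
F5 | step 3 | lithium (3R,4S)-4-[(tert-butyldimethylsilyl)oxy]-3-(prop-2-en-1-yl)cyclopent-1-en-1-olate | C=CC[C@@H]1C=C(O[Li])C[C@@H]1O[Si](C)(C)C(C)(C)C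
F6 | step 3 | 2-(trimethylsilyl)oct-1-en-3-one | C=C(C(=O)CCCCC)[Si](C)(C)C
F7 | step 3 | (2R,3R,4S)-4-[(tert-butyldimethylsilyl)oxy]-2-[3-oxo-2-(trimethylsilyl)octyl]-3-(prop-2-en-1-yl)cyclopentan-1-one (mixture at the silyl-bearing carbon) | CCCCCC(=O)C(C[C@H]1C(=O)C[C@H](O[Si](C)(C)C(C)(C)C)[C@@H]1CC=C)[Si](C)(C)C
F8 | step 5 | 2-[(1R,2R,5S)-5-[(tert-butyldimethylsilyl)oxy]-3-oxo-2-(3-oxooctyl)cyclopentyl]acetaldehyde | CCCCCC(=O)CC[C@H]1C(=O)C[C@H](O[Si](C)(C)C(C)(C)C)[C@@H]1CC=O
F9 | step 5 | (5Z)-7-[(1R,2R,5S)-5-[(tert-butyldimethylsilyl)oxy]-3-oxo-2-(3-oxooctyl)cyclopentyl]hept-5-enoic acid | CCCCCC(=O)CC[C@H]1C(=O)C[C@H](O[Si](C)(C)C(C)(C)C)[C@@H]1C/C=C\CCCC(=O)O
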